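**Retrosynthetic overview**

1. The linoleate C–O bond is cut to linoleic acid and a primary alcohol, and the methyl ketone is carried as a dioxolane. The C(=CH2) unit on ring carbon C1 goes back to a cyclobutyl ketone, made from a Weinreb amide and a 3-silyloxypropyl Grignard reagent.
2. The trans keto ester is the retro-Claisen product of a 3-acetylbicyclo[3.2.0]heptan-2-one. The five-membered ring is cut between its carbonyl carbon and the acetylated CH2, and C1 (then α to the ester) is equilibrated to trans.
3. Feature: with the cyclobutane numbered C1 (alkene arm), C2 (3-oxobutyl arm), C3 (CMe2), C4 (CH2), the ring is isobutylene (C3, C4) added across Cα=Cβ of cyclopent-2-enone. The enone carbonyl carbon is the later C(=CH2) carbon on C1, and enone C4 and C5 are the two CH2 groups of the oxobutyl arm on C2.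
4. Ring order: the cyclobutane is the only ring made (step 1, bonds C1–C4 and C2–C3). The cyclopentanone comes with the enone and is opened in step 3.

Key step: step 1

Assumption (sense of induction): the enantiomer of the prolinol-derived Lewis acid is taken to be the one that leaves open the 2Re,3Re face of bound cyclopentenone.

Remark (catalyst): the oxazaborolidine is prepared beforehand by condensing the diarylprolinol with the arylboronic acid (toluene, azeotropic water removal) and is activated in the flask with AlBr3. It is a catalyst and is neither numbered nor counted.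

**Route**

Step 1
Reactants: 1 cyclopent-2-en-1-one; 2 isobutylene (2-methylpropene)
Product: 3 (1R,5R)-6,6-dimethylbicyclo[3.2.0]heptan-2-one (cis-fused)
Conditions: chiral Lewis acid (50 mol%; B-(2,4,6-trifluorophenyl)oxazaborolidine from α,α-bis(2,3-dimethylphenyl)prolinol, activated with AlBr3; enantiomer as required to give (1R,5R)-3), 2 (excess, condensed), CH2Cl2, −78 °C, hν (366 nm)
Reagents that add atoms: none
Why: Binding of the carbonyl oxygen of 1 to boron shifts its ππ* band to longer wavelength, so that at 366 nm the complex should be excited in preference to free 1; after intersystem crossing its triplet adds to isobutylene stepwise, one C–C bond giving a triplet 1,4-biradical that after spin inversion either collapses to the cyclobutane or reverts. The closest known reaction type is the enone–alkene [2+2] photocycloaddition in its enantioselective form under AlBr3-activated oxazaborolidine catalysis, worked out on cyclohex-2-enones with simple alkenes including isobutylene. The cyclobutane is closed by 1,4-biradical recombination, which forms C1–C7 and C5–C6 of the bicycle (C1–C4 and C2–C3 of the target ring). C5 is set by the catalyst, whose aryl group covers one face of the bound enone so that the alkene adds to the open 2Re,3Re face; C1 follows because a five-membered enone cannot twist and only the cis ring fusion can form, and C1 is re-set by equilibration later in any case. The step needs only head-to-tail regiochemistry and enantiofacial selectivity: electron-rich 1,1-disubstituted alkenes normally place their substituted carbon on Cβ, which is expected to persist for the Lewis-acid-bound enone, and the two identical methyl groups of isobutylene remove any exo/endo question. AlBr3 is kept slightly below one equivalent relative to the oxazaborolidine so that no free aluminium halide is present to oligomerise isobutylene.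

Step 2
Reactants: 3 (1R,5R)-6,6-dimethylbicyclo[3.2.0]heptan-2-one
Product: 5 (1R,5R)-3-acetyl-6,6-dimethylbicyclo[3.2.0]heptan-2-one (C3 epimers and enol tautomers), via lithium enolate 4 (not isolated)
Conditions: LiHMDS (1.05 equiv), toluene, 0 °C; AcCl (0.5 equiv), 0 °C → rt; aq. NH4Cl; unreacted 3 recovered and resubmitted
Reagents that add atoms: acetyl chloride, CC(=O)Cl
Why: Claisen-type C-acylation of a ketone lithium enolate with an acid chloride in a non-polar solvent; deprotonation should occur only at the C3 methylene, because an enolate toward C1 would place a double bond at the fusion carbon of the strained bicycle, and half of the enolate serves as base for the more acidic β-diketone, hence 0.5 equiv of AcCl.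

Step 3
Reactants: 5 (1R,5R)-3-acetyl-6,6-dimethylbicyclo[3.2.0]heptan-2-one
Product: 7 methyl (1S,2R)-3,3-dimethyl-2-(3-oxobutyl)cyclobutane-1-carboxylate (trans), via cis keto ester 6 (not isolated)
Conditions: NaOMe (0.5 equiv), MeOH, reflux; AcOH quench
Reagents that add atoms: methanol, CO
Why: Retro-Claisen alcoholysis of a β-diketone: methoxide adds to the strained ring carbonyl, the adduct expels C3 as the methyl ketone enolate and the five-membered ring opens with release of strain to the cis ester 6, whose C1–H (now α to the ester) is equilibrated by the same base to the less crowded trans isomer, which sets C1 as S.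

Step 4
Reactants: 7 methyl (1S,2R)-3,3-dimethyl-2-(3-oxobutyl)cyclobutane-1-carboxylate
Product: 8 methyl (1S,2R)-3,3-dimethyl-2-[2-(2-methyl-1,3-dioxolan-2-yl)ethyl]cyclobutane-1-carboxylate
Conditions: ethylene glycol (5 equiv), PPTS (0.1 equiv), benzene, reflux (Dean–Stark)
Reagents that add atoms: ethylene glycol, OCCO
Why: Acid-catalysed ketalisation of the unhindered methyl ketone with azeotropic removal of water; the weak pyridinium acid should leave the methyl ester and both ring stereocentres untouched.

Step 5
Reactants: 8 methyl (1S,2R)-3,3-dimethyl-2-[2-(2-methyl-1,3-dioxolan-2-yl)ethyl]cyclobutane-1-carboxylate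
Product: 9 (1S,2R)-N-methoxy-N,3,3-trimethyl-2-[2-(2-methyl-1,3-dioxolan-2-yl)ethyl]cyclobutane-1-carboxamide
Conditions: MeNH(OMe)·HCl (1.5 equiv), i-PrMgCl (3.0 equiv), THF, −20 → 0 °C; aq. NH4Cl
Reagents that add atoms: N,O-dimethylhydroxylamine hydrochloride, CNOC.Cl
Why: Direct Weinreb amide formation by aminolysis of the ester with the chloromagnesium amide made in the flask, at a temperature where the ketal and the trans ring configuration are not affected.

Step 6
Reactants: 9 (1S,2R)-N-methoxy-N,3,3-trimethyl-2-[2-(2-methyl-1,3-dioxolan-2-yl)ethyl]cyclobutane-1-carboxamide; 10 (3-bromopropoxy)(tert-butyl)dimethylsilane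
Product: 12 4-[(tert-butyldimethylsilyl)oxy]-1-{(1S,2R)-3,3-dimethyl-2-[2-(2-methyl-1,3-dioxolan-2-yl)ethyl]cyclobutyl}butan-1-one, via Grignard reagent 11 (not isolated)
Conditions: 10, Mg turnings, THF, 40 °C (I2 to initiate); then 9, THF, 0 °C → rt; aq. NH4Cl
Reagents that add atoms: none
Why: Grignard addition to a Weinreb amide, in which the magnesium chelate of the tetrahedral adduct persists until work-up so that the ketone forms without over-addition; dioxolane and silyl ether are inert.

Step 7
Reactants: 12 4-[(tert-butyldimethylsilyl)oxy]-1-{(1S,2R)-3,3-dimethyl-2-[2-(2-methyl-1,3-dioxolan-2-yl)ethyl]cyclobutyl}butan-1-one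
Product: 13 tert-butyl{[4-{(1S,2R)-3,3-dimethyl-2-[2-(2-methyl-1,3-dioxolan-2-yl)ethyl]cyclobutyl}pent-4-en-1-yl]oxy}dimethylsilane
Conditions: Ph3PCH3Br, KOt-Bu, THF, 0 °C → reflux
Reagents that add atoms: methyltriphenylphosphonium bromide, C[P+](c1ccccc1)(c1ccccc1)c1ccccc1.[Br-]
Why: Wittig methylenation with the non-stabilised ylide; the basic medium can only move C1 (α to the ketone) toward the trans arrangement already present, and after olefination C1 is no longer epimerisable.

Step 8
Reactants: 13 tert-butyl{[4-{(1S,2R)-3,3-dimethyl-2-[2-(2-methyl-1,3-dioxolan-2-yl)ethyl]cyclobutyl}pent-4-en-1-yl]oxy}dimethylsilane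
Product: 14 4-{(1S,2R)-3,3-dimethyl-2-[2-(2-methyl-1,3-dioxolan-2-yl)ethyl]cyclobutyl}pent-4-en-1-ol
Conditions: TBAF (1.2 equiv), THF, 0 °C → rt; H2O
Reagents that add atoms: none
Why: Fluoride-induced desilylation driven by the strong Si–F bond; ketal and alkene do not react.

Step 9
Reactants: 14 4-{(1S,2R)-3,3-dimethyl-2-[2-(2-methyl-1,3-dioxolan-2-yl)ethyl]cyclobutyl}pent-4-en-1-ol; 15 linoleic acid
Product: 16 4-{(1S,2R)-3,3-dimethyl-2-[2-(2-methyl-1,3-dioxolan-2-yl)ethyl]cyclobutyl}pent-4-en-1-yl (9Z,12Z)-octadeca-9,12-dienoate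
Conditions: EDC·HCl (1.3 equiv), DMAP (0.2 equiv), CH2Cl2, 0 °C → rt, argon
Reagents that add atoms: none
Why: Steglich esterification, in which the carbodiimide activates the acid as its O-acylisourea and DMAP passes the acyl group to the primary alcohol under neutral conditions that should leave the skipped (Z,Z)-diene and the ketal unchanged.

Step 10
Reactants: 16 4-{(1S,2R)-3,3-dimethyl-2-[2-(2-methyl-1,3-dioxolan-2-yl)ethyl]cyclobutyl}pent-4-en-1-yl (9Z,12Z)-octadeca-9,12-dienoate
Product: 17 4-[(1S,2R)-3,3-dimethyl-2-(3-oxobutyl)cyclobutyl]pent-4-en-1-yl (9Z,12Z)-octadeca-9,12-dienoate (IN0146)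
Conditions: PPTS (0.2 equiv), acetone/H2O (10:1), 50 °C, argon
Reagents that add atoms: water, O
Why: Mild acid-catalysed ketal hydrolysis (exchange into acetone/water); the pyridinium acid should be too weak to protonate the 1,1-disubstituted alkene next to the cyclobutane, to move the skipped diene or to cleave the ester.

**Compound list**

1 | cyclopent-2-en-1-one | O=C1C=CCC1 | starting material
2 | isobutylene (2-methylpropene) | C=C(C)C | starting material
3 | (1R,5R)-6,6-dimethylbicyclo[3.2.0]heptan-2-one | O=C1[C@@H]2CC(C)(C)[C@@H]2CC1 | intermediate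
4 | lithium (1R,5R)-6,6-dimethylbicyclo[3.2.0]hept-2-en-2-olate | [Li]OC1=CC[C@H]2C(C)(C)C[C@@H]12 | intermediate
5 | (1R,5R)-3-acetyl-6,6-dimethylbicyclo[3.2.0]heptan-2-one (C3 unassigned) | O=C1[C@@H]2CC(C)(C)[C@@H]2CC1C(C)=O | intermediate
6 | methyl (1R,2R)-3,3-dimethyl-2-(3-oxobutyl)cyclobutane-1-carboxylate (cis) | COC(=O)[C@@H]1CC(C)(C)[C@@H]1CCC(C)=O | intermediate
7 | methyl (1S,2R)-3,3-dimethyl-2-(3-oxobutyl)cyclobutane-1-carboxylate (trans) | COC(=O)[C@H]1CC(C)(C)[C@@H]1CCC(C)=O | intermediate
8 | methyl (1S,2R)-3,3-dimethyl-2-[2-(2-methyl-1,3-dioxolan-2-yl)ethyl]cyclobutane-1-carboxylate | COC(=O)[C@H]1CC(C)(C)[C@@H]1CCC1(C)OCCO1 | intermediate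
9 | (1S,2R)-N-methoxy-N,3,3-trimethyl-2-[2-(2-methyl-1,3-dioxolan-2-yl)ethyl]cyclobutane-1-carboxamide | CON(C)C(=O)[C@H]1CC(C)(C)[C@@H]1CCC1(C)OCCO1 | intermediate
10 | (3-bromopropoxy)(tert-butyl)dimethylsilane | CC(C)(C)[Si](C)(C)OCCCBr | starting material
11 | {3-[(tert-butyldimethylsilyl)oxy]propyl}magnesium bromide | CC(C)(C)[Si](C)(C)OCCC[Mg]Br | intermediate
12 | 4-[(tert-butyldimethylsilyl)oxy]-1-{(1S,2R)-3,3-dimethyl-2-[2-(2-methyl-1,3-dioxolan-2-yl)ethyl]cyclobutyl}butan-1-one | CC(C)(C)[Si](C)(C)OCCCC(=O)[C@H]1CC(C)(C)[C@@H]1CCC1(C)OCCO1 | intermediate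
13 | tert-butyl{[4-{(1S,2R)-3,3-dimethyl-2-[2-(2-methyl-1,3-dioxolan-2-yl)ethyl]cyclobutyl}pent-4-en-1-yl]oxy}dimethylsilane | C=C(CCCO[Si](C)(C)C(C)(C)C)[C@H]1CC(C)(C)[C@@H]1CCC1(C)OCCO1 | intermediate
14 | 4-{(1S,2R)-3,3-dimethyl-2-[2-(2-methyl-1,3-dioxolan-2-yl)ethyl]cyclobutyl}pent-4-en-1-ol | C=C(CCCO)[C@H]1CC(C)(C)[C@@H]1CCC1(C)OCCO1 | intermediate
15 | linoleic acid, (9Z,12Z)-octadeca-9,12-dienoic acid | CCCCC/C=C\C/C=C\CCCCCCCC(=O)O | starting material
16 | 4-{(1S,2R)-3,3-dimethyl-2-[2-(2-methyl-1,3-dioxolan-2-yl)ethyl]cyclobutyl}pent-4-en-1-yl (9Z,12Z)-octadeca-9,12-dienoate | C=C(CCCOC(=O)CCCCCCC/C=C\C/C=C\CCCCC)[C@H]1CC(C)(C)[C@@H]1CCC1(C)OCCO1 | intermediate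
17 | 4-[(1S,2R)-3,3-dimethyl-2-(3-oxobutyl)cyclobutyl]pent-4-en-1-yl (9Z,12Z)-octadeca-9,12-dienoate (IN0146) | C=C(CCCOC(=O)CCCCCCC/C=C\C/C=C\CCCCC)[C@H]1CC(C)(C)[C@@H]1CCC(C)=O | target

**Step count**

Total: 10 steps. Longest linear sequence: 10 steps (1 and 2 to 17); compounds 10 and 15 are bought and enter directly.

**Steps most likely to fail**

Step 1. Enantiofacial discrimination may be poor if free cyclopentenone competes for the light or if the five-ring enone sits less rigidly on the Lewis acid than its six-ring relatives. The head-to-tail preference may erode, and the Lewis acid may start cationic oligomerisation of isobutylene. The fallback sets out from 1 and 2 and comes back at 3. Uncatalysed irradiation of 1 with excess 2 (Pyrex, λ > 300 nm, CH2Cl2, −40 °C) should give racemic cis-6,6-dimethylbicyclo[3.2.0]heptan-2-one F1 after removal of the head-to-head isomer. L-Selectride (THF, −78 °C) should attack the convex face and give racemic endo-6,6-dimethylbicyclo[3.2.0]heptan-2-ol F2. Lipase-catalysed transesterification (Burkholderia cepacia lipase or CAL-B, vinyl acetate, MTBE) is expected, by the empirical rule for secondary alcohols, to acylate the (2R)-carbinol and leave (1R,2S,5R)-6,6-dimethylbicyclo[3.2.0]heptan-2-ol F3. This is separated from (1S,2R,5S)-6,6-dimethylbicyclo[3.2.0]heptan-2-yl acetate F4 and oxidised (Dess–Martin periodinane, CH2Cl2) to 3.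

Step 3. Methoxide may attack the acetyl carbonyl instead of the ring carbonyl, which only returns 3. The cis ester may re-close by Claisen condensation or the free methyl ketone may undergo aldol chemistry during the long exposure to base, and the equilibration of C1 to trans may stay incomplete. The fallback sets out from 5 and comes back at 8, separating an irreversible ring opening from the epimerisation. Aqueous KOH (EtOH/H2O, reflux) should cleave 5 to (1R,2R)-3,3-dimethyl-2-(3-oxobutyl)cyclobutane-1-carboxylic acid F5, the carboxylate making the opening irreversible. MeI/K2CO3 (DMF) gives the cis keto ester 6, and ketalisation as in step 4 gives methyl (1R,2R)-3,3-dimethyl-2-[2-(2-methyl-1,3-dioxolan-2-yl)ethyl]cyclobutane-1-carboxylate F6. With the ketone masked, NaOMe/MeOH at reflux can then equilibrate C1 without re-closure or aldol chemistry, to give 8. A further chance to complete the equilibration exists at ketone 12 (DBU, or the basic Wittig medium).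

Step 2. The enolate may be acylated on oxygen, or proton transfer from the product may stall conversion. The fallback sets out from 3 and comes back at 5 by an aldol–oxidation sequence. LDA (THF, −78 °C) followed by acetaldehyde should give (1R,5R)-3-(1-hydroxyethyl)-6,6-dimethylbicyclo[3.2.0]heptan-2-one F7 as a diastereomer mixture, which Dess–Martin periodinane (CH2Cl2) oxidises to 5.

**Further compounds**

F1 | step 1 | racemic cis-6,6-dimethylbicyclo[3.2.0]heptan-2-one | O=C1[C@@H]2CC(C)(C)[C@@H]2CC1.O=C1[C@H]2CC(C)(C)[C@H]2CC1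
F2 | step 1 | racemic endo-(1R*,2S*,5R*)-6,6-dimethylbicyclo[3.2.0]heptan-2-ol | O[C@@H]1[C@@H]2CC(C)(C)[C@@H]2CC1.O[C@H]1[C@H]2CC(C)(C)[C@H]2CC1
F3 | step 1 | (1R,2S,5R)-6,6-dimethylbicyclo[3.2.0]heptan-2-ol | O[C@@H]1[C@@H]2CC(C)(C)[C@@H]2CC1
F4 | step 1 | (1S,2R,5S)-6,6-dimethylbicyclo[3.2.0]heptan-2-yl acetate | CC(=O)O[C@H]1[C@H]2CC(C)(C)[C@H]2CC1
F5 | step 3 | (1R,2R)-3,3-dimethyl-2-(3-oxobutyl)cyclobutane-1-carboxylic acid | OC(=O)[C@@H]1CC(C)(C)[C@@H]1CCC(C)=O
F6 | step 3 | methyl (1R,2R)-3,3-dimethyl-2-[2-(2-methyl-1,3-dioxolan-2-yl)ethyl]cyclobutane-1-carboxylate | COC(=O)[C@@H]1CC(C)(C)[C@@H]1CCC1(C)OCCO1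
F7 | step 2 | (1R,5R)-3-(1-hydroxyethyl)-6,6-dimethylbicyclo[3.2.0]heptan-2-one | O=C1[C@@H]2CC(C)(C)[C@@H]2CC1C(C)O
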